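**Strategy.** The carbocycle of the target holds a non-enolisable 1,3-diketone, C5'(=O)–C6'(CH3)2–C7'(=O). The target is therefore the C-acyl isomer of an enol δ-lactone in which the C5' acyl group sits on the enol oxygen of C7'. The route builds that isomer, a spiro pyrano-lactone, by a domino Knoevenagel/oxa-Diels–Alder reaction of a dimethylketene-dimer-derived enol lactone, isobutyraldehyde and (+)-β-pinene, which sets both new stereocentres. A catalytic, methoxide-triggered O-to-C acyl shift then opens the lactone and closes the cyclohexenedione ring by forming the C5'–C6' bond. No protecting group or redox step is needed.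

Key step: step 4

Assumption: (1R,5R)-(+)-β-pinene is bought as the single enantiomer (the less common antipode, but offered commercially). Locants are unprimed for the bicyclo[3.1.1]heptane unit and primed for the oxygen heterocycle, as in spiro[bicyclo[3.1.1]heptane-2,2'-chromene].

Step 1
Reactants: 1 tert-butyl acetate; 2 2,2,4,4-tetramethylcyclobutane-1,3-dione
Product: 5 tert-butyl 4,4,6-trimethyl-3,5-dioxoheptanoate, via lithium enolate of tert-butyl acetate 3 (not isolated), via lithium cyclobutanone aldolate 4 (not isolated)
Conditions: LiN(iPr)2 (1.05 equiv), THF, −78 °C; then 2, −78 °C → rt; AcOH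
Reagents that add atoms: none
Why: Aldol addition of ester enolate 3 to one carbonyl of the strained dione gives aldolate 4, whose alkoxide expels the neighbouring ring carbon as a ketone enolate on warming (strain-releasing retro-Claisen ring opening, the known base cleavage of 3-hydroxycyclobutanones derived from 2), and internal proton transfer from the new β-keto ester methylene makes the sequence irreversible; no stereocenter is formed.

Step 2
Reactants: 5 tert-butyl 4,4,6-trimethyl-3,5-dioxoheptanoate
Product: 8 5,5-dimethyl-6-(propan-2-ylidene)oxane-2,4-dione, via 4,4,6-trimethyl-3,5-dioxoheptanoic acid 6 (not isolated), via mixed trifluoroacetic anhydride 7 (not isolated)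
Conditions: TFA, TFAA, CH2Cl2, 0 °C → rt
Reagents that add atoms: none
Why: Acidolysis of the tert-butyl ester gives acid 6, which is activated as mixed anhydride 7 and should acylate the C5 ketone oxygen before it can decarboxylate (enol lactonisation, the TFA/TFAA pyranone cyclisation of 3,5-dioxoalkanoates); because C4 is quaternary the C5 ketone can enolise only toward C6, so the exocyclic tetrasubstituted enol lactone is the only six-membered outcome, and no stereocenter is formed.

Step 3
Reactants: 8 5,5-dimethyl-6-(propan-2-ylidene)oxane-2,4-dione; 9 2-methylpropanal; 10 (1R,5R)-(+)-β-pinene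
Product: 12 (1S,2S,4'R,5R)-6,6,8',8'-tetramethyl-4'-(propan-2-yl)-7'-(propan-2-ylidene)-3',4',7',8'-tetrahydro-5'H-spiro[bicyclo[3.1.1]heptane-2,2'-pyrano[4,3-b]pyran]-5'-one, via alkylidene lactone heterodiene 11 (not isolated)
Conditions: NaOAc (20 mol %), AcOH (20 mol %), 4 Å MS, toluene, 10 (5 equiv), sealed tube, 80 °C
Reagents that add atoms: none
Why: Domino Knoevenagel condensation/inverse-electron-demand oxa-Diels–Alder reaction: the acidic β-keto lactone 8 condenses with 9 to the doubly activated, s-cis-locked 1-oxadiene 11, which should add thermally to the 1,1-disubstituted alkene of 10 through its ketone oxygen (the more electron-rich oxygen in the polarised transition state, as in O-alkylation of β-keto esters) with oxygen bonding to the fully substituted pinene carbon; approach to the alkene face opposite the gem-dimethyl bridge sets the spiro centre C2, the endo/exo orientation sets C4' (bridgehead C1 endo gives the required 4'R isomer), and the 4'-epimer expected alongside would be removed by chromatography.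

Step 4
Reactants: 12 spiro pyrano-lactone from step 3
Product: 14 (1S,2S,4'R,5R)-6,6,6',6',8',8'-hexamethyl-4'-(propan-2-yl)-3',4'-dihydrospiro[bicyclo[3.1.1]heptane-2,2'-chromene]-5',7'(6'H,8'H)-dione, via ring-opened sodium enolate 13 (not isolated)
Conditions: NaOMe (20 mol %), dry THF, 0 °C → 50 °C; aq. NH4Cl
Reagents that add atoms: none
Why: Methoxide adds to the lactone carbonyl (C5') of 12, the acyl–oxygen bond breaks and the tetrasubstituted ketone enolate 13 is released next to the new methyl ester; the enolate carbon (the former isopropylidene carbon) then attacks that ester, methoxide is expelled and re-enters the cycle, so the net change is an O-to-C 1,3-acyl shift that forms the C5'–C6' bond. The closest known reaction type is the alkoxide-mediated enol lactone to cyclic 1,3-diketone rearrangement (alkylidene phthalides to indane-1,3-diones, ylidene butenolides to cyclopentene-1,3-diones), and the closure itself is a Dieckmann-type Claisen condensation of the kind by which catalytic methoxide converts dimethylketene oligomers into fully substituted, non-enolisable cyclohexane-1,3,5-triones. The carbocycle closes in a 6-(enolendo)-exo-trig mode while the six-membered lactone opens. No stereocenter is formed, and the four existing ones (C1, C2, C5, C4') carry no acidic hydrogen, so they should be carried through unchanged. The step needs C-acylation to prevail over O-acylation and over retro-Claisen attack of methoxide on the side-chain ketone: O-acylation only regenerates 12, the C-acyl isomer is favoured by the usual energy gap between an enol ester and a 1,3-diketone, and the ketone of 13 is flanked by a quaternary and a tertiary carbon, which together with the low stationary amount of methoxide in an aprotic solvent should keep cleavage slow.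

**Compound list**

1 | tert-butyl acetate | CC(=O)OC(C)(C)C | starting material
2 | 2,2,4,4-tetramethylcyclobutane-1,3-dione | CC1(C)C(=O)C(C)(C)C1=O | starting material
3 | lithium enolate of tert-butyl acetate | [Li+].[O-]C(=C)OC(C)(C)C | intermediate
4 | lithium alkoxide of tert-butyl 2-(1-hydroxy-2,2,4,4-tetramethyl-3-oxocyclobutyl)acetate | [Li+].[O-]C1(CC(=O)OC(C)(C)C)C(C)(C)C(=O)C1(C)C | intermediate
5 | tert-butyl 4,4,6-trimethyl-3,5-dioxoheptanoate | CC(C)C(=O)C(C)(C)C(=O)CC(=O)OC(C)(C)C | intermediate
6 | 4,4,6-trimethyl-3,5-dioxoheptanoic acid | CC(C)C(=O)C(C)(C)C(=O)CC(=O)O | intermediate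
7 | 4,4,6-trimethyl-3,5-dioxoheptanoic trifluoroacetic anhydride | CC(C)C(=O)C(C)(C)C(=O)CC(=O)OC(=O)C(F)(F)F | intermediate
8 | 5,5-dimethyl-6-(propan-2-ylidene)oxane-2,4-dione | CC(C)=C1OC(=O)CC(=O)C1(C)C | intermediate
9 | 2-methylpropanal | CC(C)C=O | starting material
10 | (1R,5R)-(+)-β-pinene, (1R,5R)-6,6-dimethyl-2-methylidenebicyclo[3.1.1]heptane | C=C1CC[C@@H]2C[C@H]1C2(C)C | starting material
11 | 5,5-dimethyl-3-(2-methylpropylidene)-6-(propan-2-ylidene)oxane-2,4-dione (alkene geometry not fixed) | CC(C)C=C1C(=O)OC(=C(C)C)C(C)(C)C1=O | intermediate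
12 | (1S,2S,4'R,5R)-6,6,8',8'-tetramethyl-4'-(propan-2-yl)-7'-(propan-2-ylidene)-3',4',7',8'-tetrahydro-5'H-spiro[bicyclo[3.1.1]heptane-2,2'-pyrano[4,3-b]pyran]-5'-one; pyran oxygen on C2 anti to the gem-dimethyl bridge, isopropyl cis to bridgehead C1 | CC(C)[C@H]1C[C@]2(CC[C@@H]3C[C@H]2C3(C)C)OC2=C1C(=O)OC(=C(C)C)C2(C)C | intermediate
13 | sodium enolate of methyl (1S,2S,4'R,5R)-6'-(2,4-dimethyl-3-oxopentan-2-yl)-6,6-dimethyl-4'-(propan-2-yl)-3',4'-dihydrospiro[bicyclo[3.1.1]heptane-2,2'-pyran]-5'-carboxylate | [Na+].CC(C)[C@H]1C[C@]2(CC[C@@H]3C[C@H]2C3(C)C)OC(=C1C(=O)OC)C(C)(C)C([O-])=C(C)C | intermediate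
14 | (1S,2S,4'R,5R)-6,6,6',6',8',8'-hexamethyl-4'-(propan-2-yl)-3',4'-dihydrospiro[bicyclo[3.1.1]heptane-2,2'-chromene]-5',7'(6'H,8'H)-dione | CC(C)[C@H]1C[C@]2(CC[C@@H]3C[C@H]2C3(C)C)OC2=C1C(=O)C(C)(C)C(=O)C2(C)C | target

**Step count.** Total: 4 steps. Longest linear sequence: 4 steps (2 → 5 → 8 → 12 → 14).

**Steps most likely to fail**

Step 3. What may go wrong: ring closure of the cycloaddition through the lactone carbonyl oxygen instead of the ketone oxygen, weak endo/exo discrimination at C4', a competing ene reaction of the pinene, and hydrolytic opening of the enol lactone by the water of condensation. The fallback sets out from 2 and returns to the route at 13. The lithium enolate of methyl acetate (LiN(iPr)2, THF, −78 °C → rt) would open 2 as in step 1 to methyl 4,4,6-trimethyl-3,5-dioxoheptanoate F1. Knoevenagel condensation with 9 (piperidinium acetate, benzene, azeotropic removal of water) would give methyl 2-(2-methylpropylidene)-4,4,6-trimethyl-3,5-dioxoheptanoate F2, an open-chain 1-oxadiene in which only the ketone can serve as the oxygen terminus. Cycloaddition with 10 under high pressure (about 1 GPa, CH2Cl2, rt) or neat at 120 °C would give methyl (1S,2S,4'R,5R)-6'-(2,4-dimethyl-3-oxopentan-2-yl)-6,6-dimethyl-4'-(propan-2-yl)-3',4'-dihydrospiro[bicyclo[3.1.1]heptane-2,2'-pyran]-5'-carboxylate F3, again after separation from its 4'-epimer. NaN(SiMe3)2 in THF (−78 °C → rt) would turn F3 into enolate 13, which closes to 14 as in step 4. This removes the regiochemical question but not the endo/exo question, and the open-chain heterodiene is expected to be less reactive.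

Step 4. What may go wrong: return of the opened enolate by O-acylation without net turnover, or retro-Claisen attack of methoxide on the side-chain ketone before the ring closes. The fallback sets out from 12 and returns at 14. Aminolysis of the enol lactone with Me(MeO)NH·HCl and AlMe3 (CH2Cl2, 0 °C → rt) would give (1S,2S,4'R,5R)-6'-(2,4-dimethyl-3-oxopentan-2-yl)-N-methoxy-N,6,6-trimethyl-4'-(propan-2-yl)-3',4'-dihydrospiro[bicyclo[3.1.1]heptane-2,2'-pyran]-5'-carboxamide F4. LiN(SiMe3)2 (THF, −78 °C → 0 °C) would then form the ketone enolate irreversibly. Its addition to the N-methoxy-N-methylamide should stop at the chelated tetrahedral adduct, which releases 14 only on aqueous NH4Cl work-up, so no free alkoxide is present to cleave the product.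

Step 2. What may go wrong: decarboxylation of the free β-keto acid, or C-acylation of the enol, before the lactone closes. The fallback sets out from 5 and returns at 8. Heating 5 in dilute toluene at 110 °C with distillative removal of the alcohol should extrude tert-butanol in a retro-ene sense to give the acylketene 4,4,6-trimethylhept-1-ene-1,3,5-trione F5 (not isolated). Capture of the ketene by the C5 ketone oxygen, followed by loss of the C6 proton, would close 8 under neutral conditions with no free acid on the way.

**Further compounds**

F1 | step 3 | methyl 4,4,6-trimethyl-3,5-dioxoheptanoate | CC(C)C(=O)C(C)(C)C(=O)CC(=O)OC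
F2 | step 3 | methyl 2-(2-methylpropylidene)-4,4,6-trimethyl-3,5-dioxoheptanoate | CC(C)C=C(C(=O)OC)C(=O)C(C)(C)C(=O)C(C)C
F3 | step 3 | methyl (1S,2S,4'R,5R)-6'-(2,4-dimethyl-3-oxopentan-2-yl)-6,6-dimethyl-4'-(propan-2-yl)-3',4'-dihydrospiro[bicyclo[3.1.1]heptane-2,2'-pyran]-5'-carboxylate | CC(C)[C@H]1C[C@]2(CC[C@@H]3C[C@H]2C3(C)C)OC(=C1C(=O)OC)C(C)(C)C(=O)C(C)C
F4 | step 4 | (1S,2S,4'R,5R)-6'-(2,4-dimethyl-3-oxopentan-2-yl)-N-methoxy-N,6,6-trimethyl-4'-(propan-2-yl)-3',4'-dihydrospiro[bicyclo[3.1.1]heptane-2,2'-pyran]-5'-carboxamide | CC(C)[C@H]1C[C@]2(CC[C@@H]3C[C@H]2C3(C)C)OC(=C1C(=O)N(C)OC)C(C)(C)C(=O)C(C)C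
F5 | step 2 | 4,4,6-trimethylhept-1-ene-1,3,5-trione | CC(C)C(=O)C(C)(C)C(=O)C=C=O
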